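We have one flask, followed so far.

- Thursday's: starting material 0.50 M; the very flask that is asked about, followed so far
- flask: starting material 0.50 M; time 1.5 h

Thursday's run (percent of the starting material charged)

| time / min | single ring / % | open trimer / % |
|---|---|---|
| 3.00 | 6 | 0 |
| 8.00 | 9 | 0 |
| 15.0 | 22 | 2 |
| 25.0 | 29 | 3 |
| 30.0 | 33 | 6 |
| 50.0 | 42 | 11 |

(readings scatter by 2 percentage points)

- in percentages every species weighs as the starting material in it: one ring dimer counts as two
- in percentages every species weighs as the starting material in it: one open trimer counts as three
- the numbers in the tables scatter with a standard deviation of 2 percentage points

- single ring present at 1.5 h, in percent of the starting material charged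
- open trimer present at 1.5 h, in percent of the starting material charged
- ring dimer present at 1.5 h, in percent of the starting material charged
- starting material present at 1.5 h, in percent of the starting material charged

We assume that single ring forms first order in [starting material] and that the rest of the starting material goes by a route second order in it.

1. Taken as an initial slope, the single ring reading at 15.0 min gives a first reading of k = 0.0147 min⁻¹.

2. The late gain of single ring, divided by k, puts starting material near 30.7 % at 40.0 min.

3. Single ring is then 54.1 % of what was used, at a mean [starting material] of 0.327 M.

4. So we read c× = 0.385 M from these scattered readings. On our assumption, this even concentration is the [starting material] at which both routes use it equally fast, a selectivity factor in concentration units. On the same assumption, single ring made is c×·ln((c×+charge)/(c×+[starting material])), and [starting material]/(c×+[starting material]) decays exponentially at k.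

5. At 1.5 h we get 13.7 % starting material and 51.5 % single ring.

6. The weak link is k, taken from one scattered reading. Putting the 50.0 min reading through the logarithm gives 25.6 % starting material there and k = 0.0164 min⁻¹.

We commit to 11.5 % starting material and 53.4 % single ring. Keeping open trimer's share of the rest gives 11.9 % open trimer and 23.2 % ring dimer.

The forecast says 53 %, 19 %, 16 % and 12 % in the order single ring, open trimer, ring dimer, starting material: “The open trimer shows a clear lag, so it looks like a secondary product”. Our open trimer is lower and our ring dimer higher.

The flask gives 56.8 % single ring, 6.82 % open trimer, 24.3 % ring dimer and 11.7 % starting material. Open trimer stands at 6.82 % after 1.50 h and 6.87 % after 15.0 h, with open dimer at 0.353 % after 1.50 h.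

    starting material → single ring (k = 0.0170 min⁻¹)
    open dimer → ring dimer (k = 0.100 min⁻¹)
    2 starting material → open dimer (k = 0.0170 M⁻¹ min⁻¹)
    starting material + open dimer → open trimer (k = 0.0730 M⁻¹ min⁻¹)

Through c×, the flask's starting material corresponds to 53.2 % single ring. The neighbour flask charged with 0.12 M holds 18.2 % of its own charge as starting material at the same time, which c× turns into 69.3 % single ring; that flask holds 71.7 %.

(The data were computed for substances that don't exist; the scatter is artificial.)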